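**Plan**

Retrosynthetic cuts, in this order: (a) the CH2–C(=O) bond of the ring ketone, which opens the ten-membered ring to an acyl thioester carbon and a CH2–I carbon; (b) the ester C–O bond of the large lactone, giving (R)-4-iodobutan-2-ol; (c) the C–O bond of the γ-lactone and the bond between its furyl-bearing α-carbon and its β-carbon (Michael addition of a furylacetate to a γ-silyloxy enoate); (d) the furan C-5–CH2 bond.
Forward: the enoate (from dimethyl (S)-malate) and the furylacetate donor are joined by the Michael addition, the γ-lactone ring is closed first, the iodoalkyl ester is attached, and the ten-membered ring is closed last by a nickel-mediated reductive union of two electrophilic carbons (thioester carbonyl carbon and CH2–I carbon).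
Feature that makes the closure possible: the all-cis γ-lactone carries the CH2–C(=O)S arm on its β-carbon and the CH2–CO–O–CH(CH3)–CH2–CH2–I arm on its γ-carbon on the same ring face, so the acyl carbon and the iodide-bearing carbon (ketone carbon and its α-carbon in the ten-membered ring, 1,4 to the carbon bearing the ester oxygen) are held within reach and are joined at the final oxidation level.
Stereochemistry: the lactone γ-carbon is the carbinol carbon of (S)-malate; the β-carbon comes from anti (Felkin–Anh) Michael addition; the α-carbon from kinetic protonation of the lactone enolate on the face away from the two cis arms; the ring carbinol carbon comes from (R)-butane-1,3-diol and the side-chain carbinol from an (R)-selective enzymatic ketone reduction.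

Key step: step 14

Remark: Ar stands for the 5-[(3R)-3-(tert-butyldimethylsilyloxy)butyl]furan-2-yl group; the target is read as the all-cis lactone (S at its three ring carbons) with both carbinol carbons R.

Step 1
Reactants: 1 dimethyl (S)-malate
Product: 2 methyl (S)-3,4-dihydroxybutanoate
Conditions: BH3·SMe2 (1.05 equiv), NaBH4 (5 mol%), THF, 0 °C to rt; MeOH
Reagents that add atoms: none
Why: Hydroxyl-directed chemoselective ester reduction: borane should reduce only the ester next to the free hydroxyl through a five-membered alkoxyborane chelate, leaving the distal ester and the (S) centre untouched.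

Step 2
Reactants: 2 methyl (S)-3,4-dihydroxybutanoate
Product: 3 methyl (S)-3,4-bis(triethylsilyloxy)butanoate
Conditions: Et3SiCl (2.4 equiv), imidazole, DMF, 0 °C to rt
Reagents that add atoms: chlorotriethylsilane, CC[Si](Cl)(CC)CC
Why: Silyl ether formation on both hydroxyls, with no stereocentre involved.

Step 3
Reactants: 3 methyl (S)-3,4-bis(triethylsilyloxy)butanoate
Product: 4 methyl (S)-4-oxo-3-(triethylsilyloxy)butanoate
Conditions: (COCl)2, DMSO, CH2Cl2, −78 to −30 °C; Et3N, −78 to 0 °C
Reagents that add atoms: none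
Why: Swern oxidation of a primary silyl ether: the primary triethylsilyl ether should be cleaved by the chlorosulfonium species and oxidised while the secondary one stays, and the α-silyloxy aldehyde is used at once to avoid epimerisation.

Step 4
Reactants: 4 methyl (S)-4-oxo-3-(triethylsilyloxy)butanoate; 5 tert-butyl (triphenyl-λ5-phosphanylidene)acetate
Product: 6 1-tert-butyl 6-methyl (S,E)-4-(triethylsilyloxy)hex-2-enedioate
Conditions: CH2Cl2, rt
Reagents that add atoms: none
Why: Wittig olefination with a stabilised ylide in an aprotic solvent should give the E-enoate; the tert-butyl ester is chosen because it resists lactonisation in step 9.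

Step 5
Reactants: 7 methyl 2-(furan-2-yl)acetate; 8 but-3-en-2-one
Product: 9 methyl 2-[5-(3-oxobutyl)furan-2-yl]acetate
Conditions: Sc(OTf)3 (5 mol%), MeCN, 0 °C to rt
Reagents that add atoms: none
Why: Friedel–Crafts-type conjugate addition of the furan to the enone, which can only take place at the free α-position (C-5) of the 2-substituted furan.

Step 6
Reactants: 9 methyl 2-[5-(3-oxobutyl)furan-2-yl]acetate
Product: 10 methyl 2-{5-[(3R)-3-hydroxybutyl]furan-2-yl}acetate
Conditions: alcohol dehydrogenase from Lactobacillus brevis, NADP+ (cat.), i-PrOH (10% v/v), phosphate buffer pH 7, 30 °C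
Reagents that add atoms: none
Why: Biocatalytic ketone reduction: this anti-Prelog dehydrogenase should deliver hydride to the methyl ketone to give the (R)-alcohol, with propan-2-ol recycling the cofactor and the methyl ester inert at pH 7.

Step 7
Reactants: 10 methyl 2-{5-[(3R)-3-hydroxybutyl]furan-2-yl}acetate
Product: 11 methyl 2-Ar-acetate
Conditions: t-BuMe2SiCl, imidazole, DMF, rt
Reagents that add atoms: tert-butyl(chloro)dimethylsilane, CC(C)(C)[Si](C)(C)Cl
Why: Silyl ether formation protects the carbinol through the enolate, esterification and coupling steps.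

Step 8
Reactants: 11 methyl 2-Ar-acetate; 6 1-tert-butyl 6-methyl (S,E)-4-(triethylsilyloxy)hex-2-enedioate
Product: 13 1-tert-butyl 6-methyl (3S,4S)-3-(1-Ar-2-methoxy-2-oxoethyl)-4-(triethylsilyloxy)hexanedioate (both epimers at the Ar-bearing carbon), via lithium enolate 12 (not isolated)
Conditions: LiN(SiMe3)2 (1.05 equiv), THF, −78 °C; then 6, −78 °C; aq. NH4Cl at −78 °C
Reagents that add atoms: none
Why: Michael addition of a lithium ester enolate to a γ-silyloxy E-enoate: by the Felkin–Anh model the enolate should enter anti to the C–OSi bond with the allylic hydrogen eclipsing the alkene, which sets the new β-centre anti to the silyloxy group (the relationship that becomes cis on the lactone), while the Ar-bearing carbon is left as a mixture for step 12.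

Step 9
Reactants: 13 1-tert-butyl 6-methyl (3S,4S)-3-(1-Ar-2-methoxy-2-oxoethyl)-4-(triethylsilyloxy)hexanedioate
Product: 15 2-[(2S,3S)-4-Ar-3-(2-tert-butoxy-2-oxoethyl)-5-oxooxolan-2-yl]acetic acid (both epimers at C-4 of the oxolane), via silyl ether acid 14 (not isolated)
Conditions: LiOH·H2O (3 equiv), THF/H2O, 0 °C to rt; 1 M HCl to pH 3; then CSA (0.2 equiv), CH2Cl2, rt
Reagents that add atoms: lithium hydroxide, [Li+].[OH-]
Why: Saponification of the unhindered methyl ester followed by acid-catalysed desilylation and lactonisation (intramolecular transesterification): the freed hydroxyl can form a γ-lactone only with the furylacetate carbonyl, because the tert-butyl ester does not undergo acyl substitution here and the new acid is β to it, and no stereocentre changes.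

Step 10
Reactants: 16 (R)-butane-1,3-diol
Product: 17 (R)-4-iodobutan-2-ol
Conditions: I2, PPh3, imidazole, CH2Cl2, 0 °C
Reagents that add atoms: iodine, II
Why: Appel-type iodination should be selective for the primary hydroxyl of the 1,3-diol and does not involve the (R) carbinol centre.

Step 11
Reactants: 15 2-[(2S,3S)-4-Ar-3-(2-tert-butoxy-2-oxoethyl)-5-oxooxolan-2-yl]acetic acid; 17 (R)-4-iodobutan-2-ol
Product: 18 (2R)-4-iodobutan-2-yl 2-[(2S,3S)-4-Ar-3-(2-tert-butoxy-2-oxoethyl)-5-oxooxolan-2-yl]acetate (both epimers at C-4 of the oxolane)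
Conditions: EDC·HCl (1.5 equiv), DMAP (0.1 equiv), CH2Cl2, 0 °C to rt
Reagents that add atoms: none
Why: Steglich (carbodiimide) esterification with retention at the carbinol carbon, run cold with little DMAP to limit β-elimination of the activated β-acyloxy acid.

Step 12
Reactants: 18 (2R)-4-iodobutan-2-yl 2-[(2S,3S)-4-Ar-3-(2-tert-butoxy-2-oxoethyl)-5-oxooxolan-2-yl]acetate
Product: 20 (2R)-4-iodobutan-2-yl 2-[(2S,3S,4S)-4-Ar-3-(2-tert-butoxy-2-oxoethyl)-5-oxooxolan-2-yl]acetate (all-cis), via lithium lactone enolate 19 (not isolated)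
Conditions: LiN(SiMe3)2 (1.1 equiv), THF, −78 °C, 30 min; AcOH (3 equiv, in THF), −78 °C
Reagents that add atoms: none
Why: Kinetic protonation of a lactone enolate: the amide base should remove only the furyl- and carbonyl-activated proton, and the planar enolate should be protonated on the face opposite to the two cis arms, which places Ar cis to both from either epimer (stereoconvergent).

Step 13
Reactants: 20 (2R)-4-iodobutan-2-yl 2-[(2S,3S,4S)-4-Ar-3-(2-tert-butoxy-2-oxoethyl)-5-oxooxolan-2-yl]acetate
Product: 22 2-[(2S,3S,4S)-4-Ar-2-(2-{[(2R)-4-iodobutan-2-yl]oxy}-2-oxoethyl)-5-oxooxolan-3-yl]acetic acid, via trimethylsilyl ester 21 (not isolated)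
Conditions: Me3SiOTf (3 equiv), 2,6-lutidine (4 equiv), CH2Cl2, 0 °C; then aq. NaH2PO4 (pH 5)
Reagents that add atoms: none
Why: Silyl triflate-mediated cleavage of a tert-butyl ester (loss of 2-methylpropene from the O-silylated ester) under buffered, non-protic conditions that should spare the furan, the silyl ether, the iodide and the epimerisable centre, the silyl ester being hydrolysed on work-up.

Step 14
Reactants: 22 2-[(2S,3S,4S)-4-Ar-2-(2-{[(2R)-4-iodobutan-2-yl]oxy}-2-oxoethyl)-5-oxooxolan-3-yl]acetic acid
Product: 24 cordycicadin B tert-butyldimethylsilyl ether, via S-2-pyridyl thioester 23 (not isolated)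
Conditions: 2,2'-dipyridyl disulfide (1.2 equiv), PPh3 (1.2 equiv), CH2Cl2, rt; solvent change to DMI/EtOAc; syringe-pump addition (12 h) to NiBr2(4,4'-di-tert-butyl-2,2'-bipyridine) (0.5 equiv), Cp2ZrCl2 (2 equiv), Zn dust (6 equiv), DMI/EtOAc, rt, final 1 mM
Reagents that add atoms: none
Why: Proposed new method: zerovalent nickel, formed from NiBr2(4,4'-di-tert-butyl-2,2'-bipyridine) and Zn, should insert into the C–S bond of the N,S-chelating thioester 23 to give an acyl-nickel complex, the primary iodide is turned into a carbon radical by halogen abstraction at low-valent nickel or zirconium, the radical is trapped at nickel and reductive elimination forms the CH2–C(=O) bond, so that two electrophilic carbons are united and the ketone is born at its final oxidation level. The closest known reaction type is the intermolecular nickel/zirconium-mediated reductive ketone synthesis from S-2-pyridyl thioesters and primary alkyl iodides, which tolerates esters, lactones, silyl ethers and enolisable centres; new here is its use to close a medium ring. The ten-membered ring is closed in the formal 10-exo-trig mode (substitution at the trigonal acyl carbon, C=O outside the ring bond being made), by way of an eleven-membered nickelacycle. No stereocentre is created, and the five present ones, the epimerisable Ar-bearing carbon included, should be safe because the medium is neutral and non-basic. The step must favour ring closure over cyclic dimer and oligomer formation and over reduction or β-hydride elimination at the CH2–I end: the all-cis lactone holds both arms on one face, the planar ester and acyl units leave few rotors, the acyl-nickel species is long-lived and can wait for the radical on its own chain, and syringe-pump addition keeps free substrate near 1 mM. Chemoselectivity among the four carbonyl groups rests on the thioester being the only one that undergoes oxidative addition.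

Step 15
Reactants: 24 cordycicadin B tert-butyldimethylsilyl ether
Product: 25 cordycicadin B
Conditions: HF·pyridine, pyridine, THF, 0 °C to rt
Reagents that add atoms: none
Why: Fluoride-mediated desilylation under buffered acidic conditions should leave the base-sensitive β-acyloxy ester, the ketone and the epimerisable lactone carbon untouched.

**Compound list**

1 | dimethyl (S)-malate | COC(=O)C[C@H](O)C(=O)OC | starting material
2 | methyl (S)-3,4-dihydroxybutanoate | COC(=O)C[C@H](O)CO | intermediate
3 | methyl (S)-3,4-bis(triethylsilyloxy)butanoate | COC(=O)C[C@H](O[Si](CC)(CC)CC)CO[Si](CC)(CC)CC | intermediate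
4 | methyl (S)-4-oxo-3-(triethylsilyloxy)butanoate | COC(=O)C[C@H](O[Si](CC)(CC)CC)C=O | intermediate
5 | tert-butyl (triphenyl-λ5-phosphanylidene)acetate | CC(C)(C)OC(=O)C=P(c1ccccc1)(c1ccccc1)c1ccccc1 | starting material
6 | 1-tert-butyl 6-methyl (S,E)-4-(triethylsilyloxy)hex-2-enedioate | COC(=O)C[C@H](O[Si](CC)(CC)CC)/C=C/C(=O)OC(C)(C)C | intermediate
7 | methyl 2-(furan-2-yl)acetate | COC(=O)Cc1ccco1 | starting material
8 | but-3-en-2-one | CC(=O)C=C | starting material
9 | methyl 2-[5-(3-oxobutyl)furan-2-yl]acetate | COC(=O)Cc1ccc(CCC(C)=O)o1 | intermediate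
10 | methyl 2-{5-[(3R)-3-hydroxybutyl]furan-2-yl}acetate | COC(=O)Cc1ccc(CC[C@@H](C)O)o1 | intermediate
11 | methyl 2-Ar-acetate (tert-butyldimethylsilyl ether of 10) | COC(=O)Cc1ccc(CC[C@@H](C)O[Si](C)(C)C(C)(C)C)o1 | intermediate
12 | lithium enolate of 11 | COC(O[Li])=Cc1ccc(CC[C@@H](C)O[Si](C)(C)C(C)(C)C)o1 | intermediate
13 | 1-tert-butyl 6-methyl (3S,4S)-3-(1-Ar-2-methoxy-2-oxoethyl)-4-(triethylsilyloxy)hexanedioate, both epimers at the Ar-bearing carbon | COC(=O)C(c1ccc(CC[C@@H](C)O[Si](C)(C)C(C)(C)C)o1)[C@H](CC(=O)OC(C)(C)C)[C@@H](O[Si](CC)(CC)CC)CC(=O)OC | intermediate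
14 | (3S,4S)-4-(1-Ar-2-methoxy-2-oxoethyl)-6-tert-butoxy-6-oxo-3-(triethylsilyloxy)hexanoic acid, both epimers at the Ar-bearing carbon | COC(=O)C(c1ccc(CC[C@@H](C)O[Si](C)(C)C(C)(C)C)o1)[C@H](CC(=O)OC(C)(C)C)[C@@H](O[Si](CC)(CC)CC)CC(=O)O | intermediate
15 | 2-[(2S,3S)-4-Ar-3-(2-tert-butoxy-2-oxoethyl)-5-oxooxolan-2-yl]acetic acid, both epimers at C-4 | CC(C)(C)OC(=O)C[C@@H]1[C@H](CC(=O)O)OC(=O)C1c1ccc(CC[C@@H](C)O[Si](C)(C)C(C)(C)C)o1 | intermediate
16 | (R)-butane-1,3-diol | C[C@@H](O)CCO | starting material
17 | (R)-4-iodobutan-2-ol | C[C@@H](O)CCI | intermediate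
18 | (2R)-4-iodobutan-2-yl 2-[(2S,3S)-4-Ar-3-(2-tert-butoxy-2-oxoethyl)-5-oxooxolan-2-yl]acetate, both epimers at C-4 | CC(C)(C)OC(=O)C[C@@H]1[C@H](CC(=O)O[C@H](C)CCI)OC(=O)C1c1ccc(CC[C@@H](C)O[Si](C)(C)C(C)(C)C)o1 | intermediate
19 | lithium enolate of lactone 18 | CC(C)(C)OC(=O)C[C@@H]1[C@H](CC(=O)O[C@H](C)CCI)OC(O[Li])=C1c1ccc(CC[C@@H](C)O[Si](C)(C)C(C)(C)C)o1 | intermediate
20 | (2R)-4-iodobutan-2-yl 2-[(2S,3S,4S)-4-Ar-3-(2-tert-butoxy-2-oxoethyl)-5-oxooxolan-2-yl]acetate, all-cis | CC(C)(C)OC(=O)C[C@@H]1[C@H](CC(=O)O[C@H](C)CCI)OC(=O)[C@@H]1c1ccc(CC[C@@H](C)O[Si](C)(C)C(C)(C)C)o1 | intermediate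
21 | trimethylsilyl ester of 22 | C[Si](C)(C)OC(=O)C[C@@H]1[C@H](CC(=O)O[C@H](C)CCI)OC(=O)[C@@H]1c1ccc(CC[C@@H](C)O[Si](C)(C)C(C)(C)C)o1 | intermediate
22 | 2-[(2S,3S,4S)-4-Ar-2-(2-{[(2R)-4-iodobutan-2-yl]oxy}-2-oxoethyl)-5-oxooxolan-3-yl]acetic acid | OC(=O)C[C@@H]1[C@H](CC(=O)O[C@H](C)CCI)OC(=O)[C@@H]1c1ccc(CC[C@@H](C)O[Si](C)(C)C(C)(C)C)o1 | intermediate
23 | S-pyridin-2-yl thioester of 22 | O=C(C[C@@H]1[C@H](CC(=O)O[C@H](C)CCI)OC(=O)[C@@H]1c1ccc(CC[C@@H](C)O[Si](C)(C)C(C)(C)C)o1)Sc1ccccn1 | intermediate
24 | cordycicadin B tert-butyldimethylsilyl ether (ten-membered 6-oxo-9-olide, 9R, cis-fused at C-3/C-4 to the all-cis Ar-substituted γ-lactone) | C[C@@H]1CCC(=O)C[C@@H]2[C@H](CC(=O)O1)OC(=O)[C@@H]2c1ccc(CC[C@@H](C)O[Si](C)(C)C(C)(C)C)o1 | intermediate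
25 | cordycicadin B (lactone ring carbons S,S,S and all-cis; both carbinol carbons R) | C[C@@H]1CCC(=O)C[C@@H]2[C@H](CC(=O)O1)OC(=O)[C@@H]2c1ccc(CC[C@@H](C)O)o1 | target

**Count and risks**

Total step count: 15. Longest linear sequence: 11 steps (steps 1–4, 8, 9, 11–15).

Steps most likely to fail:

1. Step 14 (Proposed new method). Closure of the ten-membered ring is slow, so intermolecular coupling (cyclic dimer, oligomers) and reduction or β-hydride elimination at the iodide-bearing carbon may outrun it. The fallback sets out from 15 and returns at 24; it forms the same bond by a reaction type established for ten-membered lactones. (R)-But-3-yn-2-ol is hydrostannylated (Bu3SnH, PdCl2(PPh3)2 cat.) to (R,E)-4-(tributylstannyl)but-3-en-2-ol F1 and iodinated (I2) to (R,E)-4-iodobut-3-en-2-ol F2. Acid 15 is esterified with F2 as in step 11 to the iodovinyl ester F3, protonated as in step 12 to the all-cis lactone F4, and freed from the tert-butyl group as in step 13 to the acid F5. BH3·SMe2 should reduce the acid to the primary alcohol F6, and Dess–Martin periodinane gives the aldehyde F7. Nozaki–Hiyama–Kishi ring closure (CrCl2, NiCl2 cat., DMSO/THF, high dilution) gives the ring allylic alcohol F8. Dess–Martin oxidation to the ring enone F9 and conjugate reduction with [(Ph3P)CuH]6 give 24.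

2. Step 8. The stabilised enolate may attack the wrong alkene face, add reversibly, or act as a base towards the enoate instead of adding. The fallback sets out from 11 and 6 and returns at 13. Ester 11 is converted (LiN(SiMe3)2, Me3SiCl) into the silyl ketene acetal F10. F10 is added to 6 under Me3SiNTf2 catalysis in CH2Cl2 at −78 °C (Mukaiyama–Michael addition: neutral silicon nucleophile, Lewis-acid-activated acceptor, open transition state, no base present). The resulting silyl ketene acetal adduct F11 gives 13 on mild acidic work-up.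

3. Step 12. The protonation may discriminate the two faces poorly, and the new centre, being the more crowded epimer, may be lost again by enolisation in steps 13 and 14. The fallback sets out from 24 and returns to 24: the stereo-defining protonation is moved to the cis-fused bicycle, where the ten-membered ring shields one face. Compound 24, obtained as a mixture at the Ar-bearing carbon, is deprotonated at this most acidic position (LiN(SiMe3)2, 1.0 equiv, THF, −78 °C) to the lithium enolate F12 and protonated with AcOH from the convex face.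

Further compounds

F1 | step 14 | (R,E)-4-(tributylstannyl)but-3-en-2-ol | C[C@@H](O)/C=C/[Sn](CCCC)(CCCC)CCCC
F2 | step 14 | (R,E)-4-iodobut-3-en-2-ol | C[C@@H](O)/C=C/I
F3 | step 14 | (2R,3E)-4-iodobut-3-en-2-yl 2-[(2S,3S)-4-Ar-3-(2-tert-butoxy-2-oxoethyl)-5-oxooxolan-2-yl]acetate, both epimers at C-4 | CC(C)(C)OC(=O)C[C@@H]1[C@H](CC(=O)O[C@H](C)/C=C/I)OC(=O)C1c1ccc(CC[C@@H](C)O[Si](C)(C)C(C)(C)C)o1
F4 | step 14 | (2R,3E)-4-iodobut-3-en-2-yl 2-[(2S,3S,4S)-4-Ar-3-(2-tert-butoxy-2-oxoethyl)-5-oxooxolan-2-yl]acetate, all-cis | CC(C)(C)OC(=O)C[C@@H]1[C@H](CC(=O)O[C@H](C)/C=C/I)OC(=O)[C@@H]1c1ccc(CC[C@@H](C)O[Si](C)(C)C(C)(C)C)o1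
F5 | step 14 | 2-[(2S,3S,4S)-4-Ar-2-(2-{[(2R,3E)-4-iodobut-3-en-2-yl]oxy}-2-oxoethyl)-5-oxooxolan-3-yl]acetic acid | OC(=O)C[C@@H]1[C@H](CC(=O)O[C@H](C)/C=C/I)OC(=O)[C@@H]1c1ccc(CC[C@@H](C)O[Si](C)(C)C(C)(C)C)o1
F6 | step 14 | (2R,3E)-4-iodobut-3-en-2-yl 2-[(2S,3S,4S)-4-Ar-3-(2-hydroxyethyl)-5-oxooxolan-2-yl]acetate | OCC[C@@H]1[C@H](CC(=O)O[C@H](C)/C=C/I)OC(=O)[C@@H]1c1ccc(CC[C@@H](C)O[Si](C)(C)C(C)(C)C)o1
F7 | step 14 | (2R,3E)-4-iodobut-3-en-2-yl 2-[(2S,3S,4S)-4-Ar-5-oxo-3-(2-oxoethyl)oxolan-2-yl]acetate | O=CC[C@@H]1[C@H](CC(=O)O[C@H](C)/C=C/I)OC(=O)[C@@H]1c1ccc(CC[C@@H](C)O[Si](C)(C)C(C)(C)C)o1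
F8 | step 14 | ring allylic alcohol: 24 with CH(OH) in place of the ketone (both epimers) and an E double bond between the two ring CH2 carbons next to it on the CH(CH3)O side | C[C@@H]1/C=C/C(O)C[C@@H]2[C@H](CC(=O)O1)OC(=O)[C@@H]2c1ccc(CC[C@@H](C)O[Si](C)(C)C(C)(C)C)o1
F9 | step 14 | ring E-enone: 24 with an E double bond between the ketone α-carbon and the next carbon on the CH(CH3)O side | C[C@@H]1/C=C/C(=O)C[C@@H]2[C@H](CC(=O)O1)OC(=O)[C@@H]2c1ccc(CC[C@@H](C)O[Si](C)(C)C(C)(C)C)o1
F10 | step 8 | methyl trimethylsilyl ketene acetal of 11 | COC(O[Si](C)(C)C)=Cc1ccc(CC[C@@H](C)O[Si](C)(C)C(C)(C)C)o1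
F11 | step 8 | tert-butyl trimethylsilyl ketene acetal of 13 (Mukaiyama–Michael adduct) | COC(=O)C(c1ccc(CC[C@@H](C)O[Si](C)(C)C(C)(C)C)o1)[C@H](C=C(OC(C)(C)C)O[Si](C)(C)C)[C@@H](O[Si](CC)(CC)CC)CC(=O)OC
F12 | step 12 | lithium lactone enolate of 24 | C[C@@H]1CCC(=O)C[C@@H]2[C@H](CC(=O)O1)OC(O[Li])=C2c1ccc(CC[C@@H](C)O[Si](C)(C)C(C)(C)C)o1
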